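Atom numbering used throughout: C1 is the ester carbonyl, C2 the acetate CH2, C3–C6 the ring carbons (O1–O2 complete the ring), C7–C12 the side chain on C6. Compound numbers are those of the steps and of the compound list.

## Analysis of the target

The target 24 is a 1,2-dioxane: a six-membered ring of the O–O unit and C3–C6, with the methyl acetate arm (C1–C2) on C3, a methyl group on C4, and on the fully substituted C6 a methyl group and a (2E,4E)-2-methyl-6-phenylhexa-2,4-dienyl chain (C7–C12). It has three stereocentres, C3 (S), C4 (R) and C6 (R). The acetate arm and the C4 methyl are trans, and the C4 methyl and the C6 side chain are cis, so in the chair the three larger groups are equatorial and only the C6 methyl is axial. C3 and C4 are neighbours and can control one another, but C6 is a quaternary peroxide carbon one methylene away from C4, with nothing nearby to direct formation of its C–O bond. The O–O bond does not tolerate hydride reagents, main-group organometallics, free phosphines or low-valent metals for long; the ester sits β to a peroxide oxygen, so base can open the ring by E1cB elimination or by Kornblum–DeLaMare fragmentation at H3; C12 is allylic to the diene and benzylic. The problem is therefore one of order: C–C bonds that need strong organometallics must be in place before the peroxide exists, and the diene should come last. The plan rests on the unit C1–C2–C3(O), an acetate aldol pattern whose C3–O bond lies anti to the C4 methyl; Felkin–Anh addition to a C3 aldehyde would give the syn arrangement, so one inversion at C3 is part of the design.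

## Retrosynthetic reasoning

**C9–C10 (24 to 22 and 23).** The single bond between the two alkenes of the diene is cut first. A Suzuki–Miyaura coupling of the iodoalkene 22 with the purchasable alkenylboronic acid 23 forms it with retention of both double-bond geometries and delivers C10–C12 and the phenyl ring in one piece. Cutting here keeps the skipped diene and the C12 methylene out of every earlier step; the iodoalkene of 22 is a quiet spectator toward Lewis acids and oxidants. The forward reaction must run at room temperature with mild base so that the dioxane survives.

**Ester (22 to 21).** The ring-forming step releases C1 as a carboxylic acid, so the methyl ester is made afterwards from 21, under neutral conditions because of the β-peroxy ester.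

**C3–O and C2–C3 (21 to 20 to 15 and 19).** The peroxide C3–O bond is cut with inversion to the β-lactone 20, in which C3 carries the lactone oxygen. The C2–C3 bond of 20 is then cut as an acetate aldol, giving aldehyde 15 and ketene acetal 19. This uses the C3 aldehyde twice: as the electrophile for the C–C bond, and after lactonisation as a strained secondary alkyl carboxylate that the peroxide can displace, so no free β-hydroxy ester and no separate activation step are needed. Felkin–Anh addition gives the 3,4-syn lactone, and the displacement turns it into the 3,4-anti ring of 21. The forward reaction must form the ring, two bonds and the C3 stereocentre in one flask. For that the peroxide has to be masked (silyl) so that it does not add to the aldehyde, yet remain nucleophilic enough to open the lactone under a Lewis acid mild enough to spare the O–O bond.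

**C6–O (15 to 13 to 12).** The aldehyde is taken back to alcohol 13, because an aldehyde would be autoxidised in the radical step. The C6–O bond is then cut back to the 1,1-disubstituted alkene of 12, whose methylene becomes the C6 methyl. A Markovnikov radical silylperoxidation gives the tertiary silyl peroxide directly in the protected form the key step needs. A polar route through a C6 cation would be intercepted by the C3 oxygen. The price is that the C6 radical is planar, so both C6 epimers (13 and 14) form in that step and must be separated; this is accepted because it happens at a short, cheap stage.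

**C8–CH3 and C9–I (12 to 10 to 9).** Both bonds go back to the terminal alkyne 10 by carboalumination–iodination, which fixes the E geometry. It is placed before the peroxide because organoaluminium reagents destroy O–O bonds. The alkyne is carried through the coupling and the ester reduction in silylated form (8, 9).

**C5–C6 (9 to 8 to 2 and 6).** This bond is cut as an sp3–sp2 Negishi coupling between the zinc reagent 7, made from iodide 2, and bromoalkene 6. It divides the skeleton into the chiral C3–C5 unit from the hydroxy ester 1 and the achiral C6–C9 unit from 3 and 4. With the (R) ester 1, the ester carbon must become C3 and the hydroxymethyl carbon C5; the hydroxyl is therefore turned into iodide directly, and the ester is reduced only after the coupling (8 to 9).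

**Ketene acetal (19 to 18 to 16 and 17).** O-silylation of the thioester enolate of 18, itself from thiol 16 and acid chloride 17.

## Alternatives that were turned down

**Alternative 1: cyclopropylcarbinyl opening.**
- Disconnection: the C6–O bond and the C8=C9 alkene together.
- Forward key step: acid ionises the allylic carbinol at C9 of A2, which carries a cyclopropane across C6–C7–C8 and a free hydroperoxide at C3. The hydroperoxide attacks C6 from the rear as the C6–C8 bond breaks, giving the silyl ether A1.
- For it: it is the only plan that sets C6 stereospecifically, and on this point it is stronger than the chosen route. It also makes the trisubstituted alkene and the ring in one event and needs no palladium on a peroxide.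
- Against it: A2 needs a free secondary hydroperoxide at C3, itself a stereocentre to be set, together with two fully substituted cyclopropane carbons. Ionisation at C9 spreads the charge as far as C11, so capture there or elimination can compete. Attack at the fully substituted C6 has SN1 character, so the inversion may leak. The C8=C9 geometry depends on the conformation at the moment of ionisation. A1 still needs desilylation, two oxidations and esterification with the diene and peroxide present.
- Comparison: the chosen route gives up control at C6, but its risky step is one defined SN2 event and its precursor is reached in eight steps.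

**Alternative 2: aerobic ring expansion of a cyclobutanol.**
- Disconnection: both ring C–O bonds, with the C3–C6 bond of cyclobutanol A4 as the hidden connection.
- Forward key step: Co(acac)2 under oxygen turns A4 into its alkoxy radical; β-scission leaves the C3 ketone and the tertiary C6 radical, which takes up oxygen and closes on the ketone to the peroxyhemiketal A3.
- For it: the reaction type is known for cyclobutanols, both C–O bonds form in one step, and all carbon–carbon chemistry is finished before any peroxide exists.
- Against it: C6 passes through a planar radical, so there is no control there; on this point it equals the chosen route. A3 has an extra hydroxyl at C3 that must be removed by ionic reduction through a peroxycarbenium ion, and the facial selectivity of that reduction then decides C3. Ring–chain tautomerism of A3 exposes a β-keto ester and lets C4 epimerise. A4, with a quaternary carbon and the iodoalkene, costs more steps than the acyclic aldehyde 15.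
- Comparison: the chosen plan sets C3 at the correct oxidation level by inversion and needs no deoxygenation.

**Alternative 3: peroxypalladation–methoxycarbonylation.**
- Disconnection: the C3–O and C1–C2 bonds.
- Forward key step: PdCl2(MeCN)2 with benzoquinone under carbon monoxide in methanol adds the hydroperoxide oxygen of A6 to C3 of the terminal alkene; the C2–palladium bond is carbonylated to give ester A5.
- For it: it has the best step economy at the ring stage, and here it is stronger than the chosen route. Ring and ester arm arrive together, no esterification is needed, and a chair-like oxypalladation with the C4 methyl equatorial should favour the 3,4-trans ring.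
- Against it: a free tertiary hydroperoxide meets palladium and carbon monoxide. Hydroperoxides with divalent palladium turn terminal alkenes into methyl ketones by O–O heterolysis after peroxypalladation, and they oxidise carbon monoxide and zerovalent palladium. The iodoalkene cannot be present, so A5 carries a silyl placeholder and needs an extra iododesilylation. The C6 hydroperoxide of A6 still comes from an unselective step.
- Comparison: the chosen route keeps the peroxide silylated until ring closure, uses only a main-group Lewis acid there, and carries the iodide through.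

Key step: step 11

Assumption: the C6 epimers 13 and 14 formed in step 7 are taken to be separable by chromatography; the wanted series should show, after ring closure, a 1,3-diaxial contact between the C6 methyl and H4.

## Route

Step 1
Reactants: 1 methyl (R)-3-hydroxy-2-methylpropanoate
Product: 2 methyl (S)-3-iodo-2-methylpropanoate
Conditions: I2, PPh3, imidazole, CH2Cl2, 0 °C to rt
Reagents that add atoms: iodine, I-I
Why: Appel-type iodination of the primary alcohol by SN2 on the alkoxyphosphonium ion; the stereocentre is not involved (only its descriptor changes), and the ester is kept so that its carbon becomes C3 and the iodomethyl carbon C5.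

Step 2
Reactants: 3 2,3-dibromoprop-1-ene; 4 ethynyltrimethylsilane
Product: 6 (4-bromopent-4-en-1-yn-1-yl)trimethylsilane, via [(trimethylsilyl)ethynyl]magnesium bromide 5 (not isolated)
Conditions: 4, EtMgBr, THF, 0 to 40 °C; then 3, CuBr·SMe2 (5 mol %), 50 °C
Reagents that add atoms: none
Why: Deprotonation of the alkyne, then copper-catalysed substitution of the allylic bromide by the alkynyl Grignard reagent; the vinylic C–Br bond does not react and is kept as the handle for step 3.

Step 3
Reactants: 2 methyl (S)-3-iodo-2-methylpropanoate; 6 (4-bromopent-4-en-1-yn-1-yl)trimethylsilane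
Product: 8 methyl (2R)-2-methyl-4-methylidene-7-(trimethylsilyl)hept-6-ynoate, via (S)-(3-methoxy-2-methyl-3-oxopropyl)zinc iodide 7 (not isolated)
Conditions: Zn dust (activated with BrCH2CH2Br, Me3SiCl), DMF, rt; then 6, Pd(PPh3)4 (5 mol %), rt to 40 °C
Reagents that add atoms: none
Why: Zinc inserts into the primary C–I bond to give an ester-chelated β-zincio ester that is too weakly basic to disturb its own α-stereocentre; Negishi coupling with the 2-bromoalkene then forms C5–C6 and the 1,1-disubstituted alkene.

Step 4
Reactants: 8 methyl (2R)-2-methyl-4-methylidene-7-(trimethylsilyl)hept-6-ynoate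
Product: 9 (2R)-2-methyl-4-methylidene-7-(trimethylsilyl)hept-6-yn-1-ol
Conditions: iBu2AlH (2.5 equiv), CH2Cl2, −78 to 0 °C; aq. sodium potassium tartrate
Reagents that add atoms: none
Why: Hydride reduction of the ester to the C3 carbinol, needed because an ester would not survive Me3Al in step 6; at low temperature the silylalkyne and the alkene are not hydroaluminated.

Step 5
Reactants: 9 (2R)-2-methyl-4-methylidene-7-(trimethylsilyl)hept-6-yn-1-ol
Product: 10 (2R)-2-methyl-4-methylidenehept-6-yn-1-ol
Conditions: K2CO3, MeOH, rt
Reagents that add atoms: none
Why: Methoxide-mediated protodesilylation of the alkynylsilane; the conditions are mild enough that the C7 methylene between alkene and alkyne should not isomerise.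

Step 6
Reactants: 10 (2R)-2-methyl-4-methylidenehept-6-yn-1-ol
Product: 12 (2R,6E)-7-iodo-2,6-dimethyl-4-methylidenehept-6-en-1-ol, via the alkenyl(dimethyl)alane 11 (not isolated)
Conditions: Me3Al (3 equiv), Cp2ZrCl2 (0.3 equiv), CH2Cl2, 0 °C to rt; then I2, THF, −30 to 0 °C
Reagents that add atoms: trimethylaluminium, C[Al](C)C; iodine, I-I
Why: Negishi zirconium-catalysed carboalumination adds methyl and aluminium syn across the terminal alkyne with aluminium on the terminal carbon, and iodinolysis with retention gives the (E)-iodoalkene; the hydroxyl is masked in the flask as its aluminium alkoxide and the 1,1-disubstituted alkene is not carbometalated under these conditions.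

Step 7
Reactants: 12 (2R,6E)-7-iodo-2,6-dimethyl-4-methylidenehept-6-en-1-ol
Product: 13 (2R,4R,6E)-7-iodo-2,4,6-trimethyl-4-[(triethylsilyl)peroxy]hept-6-en-1-ol; 14 (2R,4S,6E)-7-iodo-2,4,6-trimethyl-4-[(triethylsilyl)peroxy]hept-6-en-1-ol
Conditions: Co(thd)2 (10 mol %; thd = 2,2,6,6-tetramethylheptane-3,5-dionate), O2 (1 atm), Et3SiH (2 equiv), ClCH2CH2Cl, rt; chromatographic separation of the C6 epimers
Reagents that add atoms: dioxygen, O=O; triethylsilane, CC[SiH](CC)CC
Why: Mukaiyama–Isayama silylperoxidation: hydrogen-atom transfer from a cobalt hydride to the unhindered 1,1-disubstituted alkene gives the tertiary C6 radical, which takes up O2 and is released as the triethylsilyl peroxide, while the hindered, electron-poor trisubstituted iodoalkene should react far more slowly. The radical is planar and remote from C4, so no facial control is expected: both C6 epimers, 13 and 14, form in the same flask, and after chromatography only 13 is carried on while 14 is set aside.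

Step 8
Reactants: 13 (2R,4R,6E)-7-iodo-2,4,6-trimethyl-4-[(triethylsilyl)peroxy]hept-6-en-1-ol
Product: 15 (2R,4R,6E)-7-iodo-2,4,6-trimethyl-4-[(triethylsilyl)peroxy]hept-6-enal
Conditions: Dess–Martin periodinane, NaHCO3, CH2Cl2, 0 °C to rt
Reagents that add atoms: none
Why: Dess–Martin oxidation of the primary alcohol under buffered conditions that leave the silyl peroxide and the iodoalkene alone; the α-methyl aldehyde is used at once to avoid epimerisation at C4.

Step 9
Reactants: 16 pyridine-2-thiol; 17 acetyl chloride
Product: 18 S-(pyridin-2-yl) ethanethioate
Conditions: Et3N, CH2Cl2, 0 °C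
Reagents that add atoms: none
Why: S-acylation of the thiol by the acid chloride with an amine base.

Step 10
Reactants: 18 S-(pyridin-2-yl) ethanethioate
Product: 19 2-({1-[(tert-butyldimethylsilyl)oxy]ethenyl}sulfanyl)pyridine
Conditions: LiN(SiMe3)2, TBSCl, THF–DMF, −78 °C
Reagents that add atoms: tert-butyldimethylsilyl chloride, CC(C)(C)[Si](C)(C)Cl
Why: Enolisation of the thioester and O-silylation of the enolate in the presence of the silyl chloride give the silyl ketene acetal; trapping at −78 °C outruns loss of thiolate from the enolate.

Step 11
Reactants: 15 (2R,4R,6E)-7-iodo-2,4,6-trimethyl-4-[(triethylsilyl)peroxy]hept-6-enal; 19 2-({1-[(tert-butyldimethylsilyl)oxy]ethenyl}sulfanyl)pyridine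
Product: 21 2-[(3S,4R,6R)-6-[(E)-3-iodo-2-methylprop-2-enyl]-4,6-dimethyl-1,2-dioxan-3-yl]acetic acid, via the syn-β-lactone 20 (not isolated)
Conditions: ZnCl2 (fused, 2 equiv), 19 (1.5 equiv), CH2Cl2, rt (to 35 °C if the lactone persists); aqueous work-up at pH 4
Reagents that add atoms: none
Why: Proposed new method: ZnCl2 activates the aldehyde of 15 for Mukaiyama aldol addition of 19, and the zinc aldolate closes on the thiopyridyl ester (4-exo-trig acyl substitution, the silyl group leaving with the thiopyridine) to give β-lactone 20, which is the known tandem Mukaiyama aldol–lactonisation. The same Lewis acid then activates the strained lactone for alkyl–oxygen cleavage, and the silyl-bearing peroxide oxygen, held four atoms away, attacks C3 from the rear in a 6-exo-tet displacement; the silylperoxonium ion so formed loses Et3Si to chloride or carboxylate, and work-up gives acid 21. The closest known reactions are the Lewis-acid-promoted invertive opening of β-lactones by tethered ether oxygens to tetrahydrofurans and the capture of carbocations by silylperoxy oxygen in peroxycarbenium annulations; their combination on a silyl peroxide has not been shown. C3 is the only new stereocentre: Felkin–Anh addition anti to the C5 chain of the α-methyl aldehyde gives the 3,4-syn lactone (3R), and the SN2 opening inverts it to 3S, the 3,4-trans dioxane with acetate arm, C4 methyl and C6 side chain all equatorial. C4 and C6 are not touched. The step needs attack at the alkyl carbon and not the acyl carbon of the lactone, which is favoured because acyl attack by a peroxide oxygen is reversible and leads nowhere, and it needs the outer rather than the inner peroxide oxygen to react, which is favoured because only the outer oxygen can shed silicon after attack. The silyl group also keeps the peroxide from adding to the aldehyde before the aldol step, and the liberated thiopyridine stays S-silylated and so should not open the lactone.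

Step 12
Reactants: 21 2-[(3S,4R,6R)-6-[(E)-3-iodo-2-methylprop-2-enyl]-4,6-dimethyl-1,2-dioxan-3-yl]acetic acid
Product: 22 methyl 2-[(3S,4R,6R)-6-[(E)-3-iodo-2-methylprop-2-enyl]-4,6-dimethyl-1,2-dioxan-3-yl]acetate
Conditions: Me3SiCHN2, PhMe–MeOH, 0 °C
Reagents that add atoms: (trimethylsilyl)diazomethane, C[Si](C)(C)C=[N+]=[N-]
Why: Esterification of the acid by protonation of the diazoalkane and O-alkylation; the conditions are neutral, so the β-peroxy ester sees no base.

Step 13
Reactants: 22 methyl 2-[(3S,4R,6R)-6-[(E)-3-iodo-2-methylprop-2-enyl]-4,6-dimethyl-1,2-dioxan-3-yl]acetate; 23 (E)-(3-phenylprop-1-en-1-yl)boronic acid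
Product: 24 methyl 2-[(3S,4R,6R)-4,6-dimethyl-6-[(2E,4E)-2-methyl-6-phenylhexa-2,4-dienyl]-1,2-dioxan-3-yl]acetate
Conditions: PdCl2(dppf) (5 mol %), K3PO4 (aq.), THF, degassed, rt
Reagents that add atoms: none
Why: Suzuki–Miyaura coupling of an alkenyl iodide with an alkenylboronic acid, which retains both alkene geometries and forms C9–C10; an iodide reacts at room temperature with a mild base, a chelating phosphine leaves little free phosphine, and dialkyl peroxides are known to survive palladium-catalysed couplings under such conditions.

## Compound list

1 | methyl (R)-3-hydroxy-2-methylpropanoate | COC(=O)[C@H](C)CO | starting material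
2 | methyl (S)-3-iodo-2-methylpropanoate | COC(=O)[C@H](C)CI | intermediate
3 | 2,3-dibromoprop-1-ene | C=C(Br)CBr | starting material
4 | ethynyltrimethylsilane | C#C[Si](C)(C)C | starting material
5 | [(trimethylsilyl)ethynyl]magnesium bromide | C[Si](C)(C)C#C[Mg]Br | intermediate
6 | (4-bromopent-4-en-1-yn-1-yl)trimethylsilane | C=C(Br)CC#C[Si](C)(C)C | intermediate
7 | (S)-(3-methoxy-2-methyl-3-oxopropyl)zinc iodide | COC(=O)[C@H](C)C[Zn]I | intermediate
8 | methyl (2R)-2-methyl-4-methylidene-7-(trimethylsilyl)hept-6-ynoate | COC(=O)[C@H](C)CC(=C)CC#C[Si](C)(C)C | intermediate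
9 | (2R)-2-methyl-4-methylidene-7-(trimethylsilyl)hept-6-yn-1-ol | OC[C@H](C)CC(=C)CC#C[Si](C)(C)C | intermediate
10 | (2R)-2-methyl-4-methylidenehept-6-yn-1-ol | OC[C@H](C)CC(=C)CC#C | intermediate
11 | dimethylaluminium (2R,6E)-7-(dimethylalumanyl)-2,6-dimethyl-4-methylidenehept-6-en-1-olate | C[Al](C)OC[C@H](C)CC(=C)C/C(C)=C/[Al](C)C | intermediate
12 | (2R,6E)-7-iodo-2,6-dimethyl-4-methylidenehept-6-en-1-ol | OC[C@H](C)CC(=C)C/C(C)=C/I | intermediate
13 | (2R,4R,6E)-7-iodo-2,4,6-trimethyl-4-[(triethylsilyl)peroxy]hept-6-en-1-ol | OC[C@H](C)C[C@@](C)(OO[Si](CC)(CC)CC)C/C(C)=C/I | intermediate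
14 | (2R,4S,6E)-7-iodo-2,4,6-trimethyl-4-[(triethylsilyl)peroxy]hept-6-en-1-ol (C6 epimer of 13, second product of step 7, separated and not carried on) | OC[C@H](C)C[C@](C)(OO[Si](CC)(CC)CC)C/C(C)=C/I | intermediate
15 | (2R,4R,6E)-7-iodo-2,4,6-trimethyl-4-[(triethylsilyl)peroxy]hept-6-enal | O=C[C@H](C)C[C@@](C)(OO[Si](CC)(CC)CC)C/C(C)=C/I | intermediate
16 | pyridine-2-thiol | Sc1ccccn1 | starting material
17 | acetyl chloride | CC(=O)Cl | starting material
18 | S-(pyridin-2-yl) ethanethioate | CC(=O)Sc1ccccn1 | intermediate
19 | 2-({1-[(tert-butyldimethylsilyl)oxy]ethenyl}sulfanyl)pyridine | C=C(O[Si](C)(C)C(C)(C)C)Sc1ccccn1 | intermediate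
20 | (4R)-4-[(2R,4R,6E)-7-iodo-4,6-dimethyl-4-[(triethylsilyl)peroxy]hept-6-en-2-yl]oxetan-2-one | O=C1C[C@H]([C@H](C)C[C@@](C)(OO[Si](CC)(CC)CC)C/C(C)=C/I)O1 | intermediate
21 | 2-[(3S,4R,6R)-6-[(E)-3-iodo-2-methylprop-2-enyl]-4,6-dimethyl-1,2-dioxan-3-yl]acetic acid | OC(=O)C[C@@H]1OO[C@@](C)(C/C(C)=C/I)C[C@H]1C | intermediate
22 | methyl 2-[(3S,4R,6R)-6-[(E)-3-iodo-2-methylprop-2-enyl]-4,6-dimethyl-1,2-dioxan-3-yl]acetate | COC(=O)C[C@@H]1OO[C@@](C)(C/C(C)=C/I)C[C@H]1C | intermediate
23 | (E)-(3-phenylprop-1-en-1-yl)boronic acid | OB(O)/C=C/Cc1ccccc1 | starting material
24 | methyl 2-[(3S,4R,6R)-4,6-dimethyl-6-[(2E,4E)-2-methyl-6-phenylhexa-2,4-dienyl]-1,2-dioxan-3-yl]acetate | COC(=O)C[C@@H]1OO[C@@](C)(C/C(C)=C/C=C/Cc2ccccc2)C[C@H]1C | target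

## Step count and least certain steps

Total step count: 13. Longest linear sequence: 10 steps (1, 3, 4, 5, 6, 7, 8, 11, 12, 13, from 1); steps 2, 9 and 10 are side branches.

**Step 11 (key step, new method).**
- What may go wrong: the lactone may form but not open through the peroxide oxygen. Chloride opening at C3, a dyotropic hydride shift to a γ-lactone or decarboxylation are the usual fates of Lewis-acid-activated β-lactones. The Lewis acid may also trigger heterolysis of the tertiary O–O bond with migration of the allyl-type C7 group. Facial selectivity of an acetate-type nucleophile on an α-methyl aldehyde may be modest, which would erode the configuration at C3.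
- Fallback (known chemistry), from 15 to 22: Wittig olefination of 15 with methyl (triphenylphosphoranylidene)acetate gives the enoate methyl (2E,4R,6R,8E)-9-iodo-4,6,8-trimethyl-6-[(triethylsilyl)peroxy]nona-2,8-dienoate F1. Desilylation with HF·pyridine in THF gives the hydroperoxide methyl (2E,4R,6R,8E)-6-hydroperoxy-9-iodo-4,6,8-trimethylnona-2,8-dienoate F2. Intramolecular peroxy-Michael addition (Et2NH, CF3CH2OH) closes the dioxane and returns to the route at 22, passing over 21 and step 12. The addition is reversible under these conditions, so the all-equatorial 3,4-trans ring should be favoured; incomplete selectivity at C3 would have to be dealt with by chromatography at that stage.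

**Step 7.**
- What may go wrong: competing hydrogen-atom transfer to the iodoalkene with loss of iodine, or addition of the intermediate peroxyl radical to the C8=C9 alkene. There is no facial control at C6, so a large share of the material is expected to end up as the wrong epimer, and the epimers may not separate at this acyclic stage. In that case separation would be postponed to the cyclic stage, where the two series differ in ring conformation.
- Fallback, from 12 to 15: a polar route that avoids radicals. Benzoylation (BzCl, pyridine) gives (2R,6E)-7-iodo-2,6-dimethyl-4-methylidenehept-6-en-1-yl benzoate F3; the ester keeps the C3 oxygen from capturing a C6 cation as a tetrahydrofuran. Acid-catalysed Markovnikov addition of hydrogen peroxide (50 % H2O2, cat. H2SO4, Et2O, 0 °C) gives (2R,4R,6E)-4-hydroperoxy-7-iodo-2,4,6-trimethylhept-6-en-1-yl benzoate F4 and its C6 epimer (2R,4S,6E)-4-hydroperoxy-7-iodo-2,4,6-trimethylhept-6-en-1-yl benzoate F5, which is removed by chromatography. Methanolysis of the wanted epimer (K2CO3, MeOH) gives (2R,4R,6E)-4-hydroperoxy-7-iodo-2,4,6-trimethylhept-6-en-1-ol F6. Silylation of both O–H groups (Et3SiCl, imidazole) gives triethyl{[(2R,4R,6E)-7-iodo-2,4,6-trimethyl-4-[(triethylsilyl)peroxy]hept-6-en-1-yl]oxy}silane F7. Swern oxidation, which turns a primary triethylsilyl ether directly into the aldehyde while the hindered tertiary silyl peroxide should remain, returns to the route at 15.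

**Step 13.**
- What may go wrong: reduction of the O–O bond by zerovalent palladium or phosphine; base-induced opening of the β-peroxy ester; palladium hydride isomerisation of the skipped diene into conjugation with the phenyl ring; protodeboronation of 23.
- Fallback, from 22 to 24: a base-free Stille coupling. Prop-2-yn-1-ylbenzene is hydrostannylated (Bu3SnH, Pd2(dba)3, PCy3) to tributyl[(E)-3-phenylprop-1-en-1-yl]stannane F8, which is coupled with 22 using PdCl2(MeCN)2 in DMF at rt, without base or added phosphine, to give 24.

**Step 3.**
- What may go wrong: slow oxidative addition of the 2-bromoalkene, so that protonation or homocoupling of the zinc reagent takes over; β-hydride elimination from the alkylpalladium intermediate.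
- Fallback, from 5 to 9: the C4–C5 bond is made instead, by Evans alkylation. The Grignard reagent 5 (made from 4 as in step 2) is coupled with excess 3-chloro-2-(chloromethyl)prop-1-ene (CuBr·SMe2) to give [4-(chloromethyl)pent-4-en-1-yn-1-yl]trimethylsilane F9. Finkelstein exchange (NaI, acetone) gives [4-(iodomethyl)pent-4-en-1-yn-1-yl]trimethylsilane F10. Alkylation of the sodium enolate of (S)-4-benzyl-3-propanoyloxazolidin-2-one (NaN(SiMe3)2, THF, −78 °C) with F10, on the enolate face away from the benzyl group, gives (4S)-4-benzyl-3-[(2R)-2-methyl-4-methylidene-7-(trimethylsilyl)hept-6-ynoyl]oxazolidin-2-one F11. Reduction with LiBH4 (Et2O–MeOH) returns to the route at 9.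

## Further compounds

F1 | step 11 | methyl (2E,4R,6R,8E)-9-iodo-4,6,8-trimethyl-6-[(triethylsilyl)peroxy]nona-2,8-dienoate | COC(=O)/C=C/[C@H](C)C[C@@](C)(OO[Si](CC)(CC)CC)C/C(C)=C/I
F2 | step 11 | methyl (2E,4R,6R,8E)-6-hydroperoxy-9-iodo-4,6,8-trimethylnona-2,8-dienoate | COC(=O)/C=C/[C@H](C)C[C@@](C)(OO)C/C(C)=C/I
F3 | step 7 | (2R,6E)-7-iodo-2,6-dimethyl-4-methylidenehept-6-en-1-yl benzoate | O=C(OC[C@H](C)CC(=C)C/C(C)=C/I)c1ccccc1
F4 | step 7 | (2R,4R,6E)-4-hydroperoxy-7-iodo-2,4,6-trimethylhept-6-en-1-yl benzoate | O=C(OC[C@H](C)C[C@@](C)(OO)C/C(C)=C/I)c1ccccc1
F5 | step 7 | (2R,4S,6E)-4-hydroperoxy-7-iodo-2,4,6-trimethylhept-6-en-1-yl benzoate | O=C(OC[C@H](C)C[C@](C)(OO)C/C(C)=C/I)c1ccccc1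
F6 | step 7 | (2R,4R,6E)-4-hydroperoxy-7-iodo-2,4,6-trimethylhept-6-en-1-ol | OC[C@H](C)C[C@@](C)(OO)C/C(C)=C/I
F7 | step 7 | triethyl{[(2R,4R,6E)-7-iodo-2,4,6-trimethyl-4-[(triethylsilyl)peroxy]hept-6-en-1-yl]oxy}silane | CC[Si](CC)(CC)OC[C@H](C)C[C@@](C)(OO[Si](CC)(CC)CC)C/C(C)=C/I
F8 | step 13 | tributyl[(E)-3-phenylprop-1-en-1-yl]stannane | CCCC[Sn](CCCC)(CCCC)/C=C/Cc1ccccc1
F9 | step 3 | [4-(chloromethyl)pent-4-en-1-yn-1-yl]trimethylsilane | ClCC(=C)CC#C[Si](C)(C)C
F10 | step 3 | [4-(iodomethyl)pent-4-en-1-yn-1-yl]trimethylsilane | ICC(=C)CC#C[Si](C)(C)C
F11 | step 3 | (4S)-4-benzyl-3-[(2R)-2-methyl-4-methylidene-7-(trimethylsilyl)hept-6-ynoyl]oxazolidin-2-one | O=C1OC[C@H](Cc2ccccc2)N1C(=O)[C@H](C)CC(=C)CC#C[Si](C)(C)C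
A1 | alternative 1 | tert-butyl-[2-[(3S,4R,6R)-4,6-dimethyl-6-[(2E,4E)-2-methyl-6-phenylhexa-2,4-dienyl]-1,2-dioxan-3-yl]ethoxy]dimethylsilane | CC(C)(C)[Si](C)(C)OCC[C@@H]1OO[C@@](C)(C/C(C)=C/C=C/Cc2ccccc2)C[C@H]1C
A2 | alternative 1 | (2E)-1-{2-[(2R,3S)-5-[(tert-butyldimethylsilyl)oxy]-3-hydroperoxy-2-methylpentyl]-1,2-dimethylcyclopropyl}-4-phenylbut-2-en-1-ol, C6 configured for rear-side attack, C8 and C9 left open because both are lost in the step | CC(C)(C)[Si](C)(C)OCC[C@H](OO)[C@H](C)C[C@@]1(C)CC1(C)C(O)/C=C/Cc1ccccc1
A3 | alternative 2 | methyl 2-[(3S,4R,6R)-3-hydroxy-6-[(E)-3-iodo-2-methylprop-2-enyl]-4,6-dimethyl-1,2-dioxan-3-yl]acetate | COC(=O)C[C@]1(O)OO[C@@](C)(C/C(C)=C/I)C[C@H]1C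
A4 | alternative 2 | methyl 2-[(2R)-1-hydroxy-4-[(E)-3-iodo-2-methylprop-2-enyl]-2,4-dimethylcyclobutyl]acetate, C1 and C4 of the ring left open because both are lost in the step | COC(=O)CC1(O)[C@H](C)CC1(C)C/C(C)=C/I
A5 | alternative 3 | methyl 2-[(3S,4R,6R)-4,6-dimethyl-6-[(E)-2-methyl-3-trimethylsilylprop-2-enyl]-1,2-dioxan-3-yl]acetate | COC(=O)C[C@@H]1OO[C@@](C)(C/C(C)=C/[Si](C)(C)C)C[C@H]1C
A6 | alternative 3 | [(1E,4R,6R)-4-hydroperoxy-2,4,6-trimethylocta-1,7-dien-1-yl]trimethylsilane | C=C[C@H](C)C[C@@](C)(OO)C/C(C)=C/[Si](C)(C)C
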